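The cyclopentane is closed last, between the isopropyl carbinol carbon C4 and the ring-fusion carbon C5. Because the C4 hydroxyl and the C7 ketone of the seven-membered ring are in a 1,4 relationship (C5 is the β-carbon of a C5=C6–C7=O enone), a SmI2-mediated ketyl–enone reductive cyclisation of a 5-(4-methyl-3-oxopentyl)cyclohepta-2,6-dienone forms C4–C5, the tertiary alcohol and the bicyclo[5.3.0] skeleton in one operation and leaves a samarium dienolate for C6 oxygenation. The cis ring fusion that the tethered closure must give is corrected at the 6,7-dione stage, where C5 equilibrates to the trans fusion before hydroxyl-directed reduction, esterification and dihydroxylation.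

Key step: step 8

Remark on numbering: daucane numbering is used (C1 quaternary ring-fusion carbon with the angular methyl; C2 and C3 ring CH2; C4 isopropyl carbinol; C5 ring-fusion CH; C6 ester carbon; C7 ketone; C8 methyl carbinol; C9 carbinol; C10 CH2); β is the face of the C1 methyl, and C1 is R in all bicyclic compounds.
Assumption: 4-methylpent-1-en-3-one, 3-methylcyclohex-2-en-1-one and 4-(benzyloxy)benzoyl chloride are taken as commercially available.

Step 1
Reactants: 1 4-methylpent-1-en-3-one
Product: 3 2-(2-bromoethyl)-2-(propan-2-yl)-1,3-dioxolane, via 1-bromo-4-methylpentan-3-one 2 (not isolated)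
Conditions: HBr (gas), ethylene glycol, CH2Cl2, 0 °C to rt
Reagents that add atoms: hydrogen bromide (Br); ethane-1,2-diol (OCCO)
Why: Conjugate hydrobromination of the enone and acid-catalysed ketalisation of the β-bromo ketone (standard β-bromo ketal synthesis) should mask the isopropyl ketone for the organometallic steps; no stereocentre is formed.

Step 2
Reactants: 3 2-(2-bromoethyl)-2-(propan-2-yl)-1,3-dioxolane; 4 3-methylcyclohex-2-en-1-one
Product: 7 trimethyl{[(3S)-3-methyl-3-{2-[2-(propan-2-yl)-1,3-dioxolan-2-yl]ethyl}cyclohex-1-en-1-yl]oxy}silane, via Grignard reagent 5 (not isolated), via magnesium enolate 6 (not isolated)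
Conditions: Mg, THF, 30 °C; then 4, Cu(OTf)2 (3 mol%), chiral N-heterocyclic carbene ligand (from its imidazolinium salt, 4 mol%, enantiomer giving 3S), Et2O, −30 °C; then Me3SiCl, Et3N, HMPA, −30 °C to rt
Reagents that add atoms: chlorotrimethylsilane (C[Si](C)(C)Cl)
Why: Copper-catalysed asymmetric conjugate addition of the Grignard reagent to the β-methyl enone should create the quaternary stereocentre (later C1) under control of the chiral carbene–copper catalyst, and O-silylation of the regiodefined magnesium enolate places the enol ether double bond next to the quaternary carbon.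

Step 3
Reactants: 7 trimethyl{[(3S)-3-methyl-3-{2-[2-(propan-2-yl)-1,3-dioxolan-2-yl]ethyl}cyclohex-1-en-1-yl]oxy}silane
Product: 8 trimethyl({5-methyl-5-{2-[2-(propan-2-yl)-1,3-dioxolan-2-yl]ethyl}bicyclo[4.1.0]heptan-1-yl}oxy)silane (cyclopropane diastereomers)
Conditions: Et2Zn, CH2I2, CH2Cl2, 0 °C
Reagents that add atoms: diiodomethane (ICI)
Why: Simmons–Smith cyclopropanation with the zinc carbenoid should occur at the electron-rich silyl enol ether; the two new cyclopropane stereocentres are erased in step 4, so their configuration does not matter.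

Step 4
Reactants: 8 trimethyl({5-methyl-5-{2-[2-(propan-2-yl)-1,3-dioxolan-2-yl]ethyl}bicyclo[4.1.0]heptan-1-yl}oxy)silane
Product: 10 (4S)-4-methyl-4-{2-[2-(propan-2-yl)-1,3-dioxolan-2-yl]ethyl}cyclohept-2-en-1-one, via 3-chloro ketone 9 (not isolated)
Conditions: FeCl3, pyridine, DMF, 0 °C to rt; then NaOAc, MeOH, reflux
Reagents that add atoms: none
Why: Saegusa–Ito ring expansion: FeCl3 should oxidise the siloxycyclopropane with cleavage of the internal bond to a β-chloro cycloheptanone, and acetate-induced loss of HCl gives the 4,4-disubstituted cycloheptenone without touching the quaternary centre.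

Step 5
Reactants: 10 (4S)-4-methyl-4-{2-[2-(propan-2-yl)-1,3-dioxolan-2-yl]ethyl}cyclohept-2-en-1-one
Product: 12 (4S)-4,7-dimethyl-4-{2-[2-(propan-2-yl)-1,3-dioxolan-2-yl]ethyl}cyclohept-2-en-1-one (C7 epimers), via lithium dienolate 11 (not isolated)
Conditions: LiN(i-Pr)2, THF, −78 °C; then MeI, −78 to 0 °C
Reagents that add atoms: iodomethane (CI)
Why: Enolate alkylation: the γ-carbon is quaternary, so the base can only form the cross-conjugated α′-enolate, which should be methylated at ring C7 (later C8); the new centre becomes sp2 in step 6.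

Step 6
Reactants: 12 (4S)-4,7-dimethyl-4-{2-[2-(propan-2-yl)-1,3-dioxolan-2-yl]ethyl}cyclohept-2-en-1-one
Product: 15 (5R)-2,5-dimethyl-5-{2-[2-(propan-2-yl)-1,3-dioxolan-2-yl]ethyl}cyclohepta-2,6-dien-1-one, via lithium dienolate 13 (not isolated), via silyl dienol ether 14 (not isolated)
Conditions: LiN(i-Pr)2, Me3SiCl, THF, −78 °C; then Pd(OAc)2, MeCN, rt
Reagents that add atoms: none
Why: Saegusa–Ito oxidation: the silyl dienol ether at the methyl-bearing α′-carbon should be palladated and undergo β-hydride elimination towards the ring CH2 to give the cross-conjugated 2-methyl dienone.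

Step 7
Reactants: 15 (5R)-2,5-dimethyl-5-{2-[2-(propan-2-yl)-1,3-dioxolan-2-yl]ethyl}cyclohepta-2,6-dien-1-one
Product: 16 (5R)-2,5-dimethyl-5-(4-methyl-3-oxopentyl)cyclohepta-2,6-dien-1-one
Conditions: PPTS, acetone/H2O, 50 °C
Reagents that add atoms: water (O)
Why: Acid-catalysed ketal hydrolysis should release the isopropyl ketone; the cross-conjugated dienone and the quaternary centre are stable to PPTS.

Step 8
Reactants: 16 (5R)-2,5-dimethyl-5-(4-methyl-3-oxopentyl)cyclohepta-2,6-dien-1-one
Product: 18 4β,7-bis(trimethylsilyloxy)-5βH-dauca-6,8-diene (cis-fused), via samarium alkoxide dienolate 17 (not isolated)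
Conditions: SmI2 (2.5 equiv), HMPA, THF, −78 to 0 °C; then Me3SiCl, Et3N, 0 °C
Reagents that add atoms: chlorotrimethylsilane (C[Si](C)(C)Cl)
Why: SmI2 transfers one electron to the cross-conjugated dienone (or to the isopropyl ketone); the radical anion couples C5, the β-carbon of the C5=C6–C7=O enone, with the carbonyl carbon C4, and a second electron gives the samarium alkoxide–dienolate 17, which is O-silylated. The closest known reaction type is the SmI2 ketyl–olefin (keto-enone) reductive cyclisation. The cyclopentane closes in the 5-exo-trig mode through the C2–C3 tether, whereas attack at the other β-carbon C9 would be 6-exo and give a bridged ring. C5 is set by the tether, which can only reach the face of C5 cis to C2 (cis ring fusion, accepted here and inverted in step 10); C4 is set by the preference of the bulky HMPA-solvated samarium-bound oxygen for the exo position anti to C6, which places O4 cis to the C1 methyl as in the target. The step needs selectivity for one of two enone double bonds and survival of the other: ring size secures the first, and the absence of a proton source, which keeps the C8=C9 enone masked as the dienolate until silylation, secures the second.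

Step 9
Reactants: 18 4β,7-bis(trimethylsilyloxy)-5βH-dauca-6,8-diene
Product: 20 4β,6-dihydroxy-5βH-dauc-8-en-7-one (cis-fused; C6 epimers), via silyloxy epoxide 19 (not isolated)
Conditions: dimethyldioxirane, acetone/CH2Cl2, −78 °C; then citric acid, MeOH, rt
Reagents that add atoms: dimethyldioxirane (CC1(C)OO1)
Why: Rubottom oxidation: the dioxirane should epoxidise the electron-rich silyl enol ether double bond C6=C7 of the 2-siloxy diene in preference to C8=C9, and acidic methanolysis of the silyloxy epoxide and of the C4 silyl ether gives the α-hydroxy ketone; the C6 configuration is irrelevant because C6 is oxidised in step 10.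

Step 10
Reactants: 20 4β,6-dihydroxy-5βH-dauc-8-en-7-one
Product: 22 4β-hydroxy-5αH-dauc-8-ene-6,7-dione (trans-fused), via cis-fused dione 21 (not isolated)
Conditions: Dess–Martin periodinane, NaHCO3, CH2Cl2, 0 °C; then Et3N (0.1 equiv), CH2Cl2, rt
Reagents that add atoms: none
Why: Dess–Martin oxidation of the α-ketol should give the 6,7-dione, in which C5 is enolisable; base-catalysed equilibration through the C5 enol is expected to favour the trans ring fusion because it moves C6 from the face of the isopropyl group on C4 to the face of the hydroxyl (thermodynamic control).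

Step 11
Reactants: 22 4β-hydroxy-5αH-dauc-8-ene-6,7-dione
Product: 23 4β,6α-dihydroxy-5αH-dauc-8-en-7-one
Conditions: Me4NBH(OAc)3, MeCN/AcOH, −25 °C
Reagents that add atoms: none
Why: Evans–Saksena hydroxyl-directed reduction: the triacetoxyborohydride should bind the C4 hydroxyl and deliver hydride intramolecularly to the β-carbonyl C6 from the face of O4, which gives the 1,3-anti 6α-alcohol, leaves the conjugated C7 ketone untouched and can only operate on the trans-fused isomer in which O4 and C6 are cis.

Step 12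
Reactants: 23 4β,6α-dihydroxy-5αH-dauc-8-en-7-one; 24 4-(benzyloxy)benzoyl chloride
Product: 25 4β-hydroxy-7-oxo-5αH-dauc-8-en-6α-yl 4-(benzyloxy)benzoate
Conditions: pyridine, DMAP, CH2Cl2, 0 °C to rt
Reagents that add atoms: none
Why: DMAP-catalysed acylation should esterify the only secondary hydroxyl (C6); the tertiary C4 hydroxyl is too hindered to react.

Step 13
Reactants: 25 4β-hydroxy-7-oxo-5αH-dauc-8-en-6α-yl 4-(benzyloxy)benzoate
Product: 26 4β,8α,9α-trihydroxy-7-oxo-5αH-daucan-6α-yl 4-(benzyloxy)benzoate
Conditions: OsO4 (5 mol%), 4-methylmorpholine N-oxide, citric acid, t-BuOH/H2O, rt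
Reagents that add atoms: 4-methylmorpholine N-oxide (C[N+]1([O-])CCOCC1); water (O)
Why: Osmium-catalysed syn-dihydroxylation (citric acid for the electron-poor enone) should add both oxygens to C8=C9 from the α-face, anti to the axial methyl on C1, setting C8 and C9 together.

Step 14
Reactants: 26 4β,8α,9α-trihydroxy-7-oxo-5αH-daucan-6α-yl 4-(benzyloxy)benzoate
Product: 27 4β,8α,9α-trihydroxy-7-oxo-5αH-daucan-6α-yl 4-hydroxybenzoate (target)
Conditions: H2 (1 atm), Pd/C, EtOAc, rt
Reagents that add atoms: none
Why: Hydrogenolysis of the benzyl aryl ether over Pd/C should free the phenol; the ketone, the aryl ester and the alcohols are inert under these conditions.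

Compound list
1 | 4-methylpent-1-en-3-one | CC(C)C(=O)C=C | starting material
2 | 1-bromo-4-methylpentan-3-one | CC(C)C(=O)CCBr | intermediate (not isolated)
3 | 2-(2-bromoethyl)-2-(propan-2-yl)-1,3-dioxolane | CC(C)C1(CCBr)OCCO1 | intermediate
4 | 3-methylcyclohex-2-en-1-one | CC1=CC(=O)CCC1 | starting material
5 | {2-[2-(propan-2-yl)-1,3-dioxolan-2-yl]ethyl}magnesium bromide | CC(C)C1(CC[Mg]Br)OCCO1 | intermediate (not isolated)
6 | bromomagnesium (3S)-3-methyl-3-{2-[2-(propan-2-yl)-1,3-dioxolan-2-yl]ethyl}cyclohex-1-en-1-olate | CC(C)C1(CC[C@]2(C)CCCC(O[Mg]Br)=C2)OCCO1 | intermediate (not isolated)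
7 | trimethyl{[(3S)-3-methyl-3-{2-[2-(propan-2-yl)-1,3-dioxolan-2-yl]ethyl}cyclohex-1-en-1-yl]oxy}silane | CC(C)C1(CC[C@]2(C)CCCC(O[Si](C)(C)C)=C2)OCCO1 | intermediate
8 | trimethyl({5-methyl-5-{2-[2-(propan-2-yl)-1,3-dioxolan-2-yl]ethyl}bicyclo[4.1.0]heptan-1-yl}oxy)silane (quaternary carbon as in 7; cyclopropane carbons unspecified) | CC(C)C1(CC[C@]2(C)CCCC3(O[Si](C)(C)C)CC32)OCCO1 | intermediate
9 | 3-chloro-4-methyl-4-{2-[2-(propan-2-yl)-1,3-dioxolan-2-yl]ethyl}cycloheptan-1-one (quaternary carbon as in 10; C3 unspecified) | CC(C)C1(CC[C@]2(C)CCCC(=O)CC2Cl)OCCO1 | intermediate (not isolated)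
10 | (4S)-4-methyl-4-{2-[2-(propan-2-yl)-1,3-dioxolan-2-yl]ethyl}cyclohept-2-en-1-one | CC(C)C1(CC[C@]2(C)CCCC(=O)C=C2)OCCO1 | intermediate
11 | lithium 5-methyl-5-{2-[2-(propan-2-yl)-1,3-dioxolan-2-yl]ethyl}cyclohepta-1,6-dien-1-olate (quaternary carbon as in 10) | CC(C)C1(CC[C@]2(C)CCC=C(O[Li])C=C2)OCCO1 | intermediate (not isolated)
12 | (4S)-4,7-dimethyl-4-{2-[2-(propan-2-yl)-1,3-dioxolan-2-yl]ethyl}cyclohept-2-en-1-one (C7 epimers) | CC(C)C1(CC[C@]2(C)CCC(C)C(=O)C=C2)OCCO1 | intermediate
13 | lithium 2,5-dimethyl-5-{2-[2-(propan-2-yl)-1,3-dioxolan-2-yl]ethyl}cyclohepta-1,6-dien-1-olate (quaternary carbon as in 12) | CC(C)C1(CC[C@]2(C)CCC(C)=C(O[Li])C=C2)OCCO1 | intermediate (not isolated)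
14 | trimethyl{[2,5-dimethyl-5-{2-[2-(propan-2-yl)-1,3-dioxolan-2-yl]ethyl}cyclohepta-1,6-dien-1-yl]oxy}silane (quaternary carbon as in 12) | CC(C)C1(CC[C@]2(C)CCC(C)=C(O[Si](C)(C)C)C=C2)OCCO1 | intermediate (not isolated)
15 | (5R)-2,5-dimethyl-5-{2-[2-(propan-2-yl)-1,3-dioxolan-2-yl]ethyl}cyclohepta-2,6-dien-1-one | CC(C)C1(CC[C@]2(C)CC=C(C)C(=O)C=C2)OCCO1 | intermediate
16 | (5R)-2,5-dimethyl-5-(4-methyl-3-oxopentyl)cyclohepta-2,6-dien-1-one | CC(C)C(=O)CC[C@]1(C)CC=C(C)C(=O)C=C1 | intermediate
17 | 4β-O,7-O-bis(diiodosamarium) 5βH-dauca-6,8-diene-4,7-diolate (cis-fused; trivalent samarium) | CC(C)[C@]1(O[Sm](I)I)CC[C@]2(C)CC=C(C)C(O[Sm](I)I)=C[C@@H]21 | intermediate (not isolated)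
18 | 4β,7-bis(trimethylsilyloxy)-5βH-dauca-6,8-diene (cis-fused) | CC(C)[C@]1(O[Si](C)(C)C)CC[C@]2(C)CC=C(C)C(O[Si](C)(C)C)=C[C@@H]21 | intermediate
19 | 6,7-epoxy-4β,7-bis(trimethylsilyloxy)-5βH-dauc-8-ene (epoxide face unspecified) | CC(C)[C@]1(O[Si](C)(C)C)CC[C@]2(C)CC=C(C)C3(O[Si](C)(C)C)OC3[C@@H]21 | intermediate (not isolated)
20 | 4β,6-dihydroxy-5βH-dauc-8-en-7-one (cis-fused; C6 epimers) | CC(C)[C@]1(O)CC[C@]2(C)CC=C(C)C(=O)C(O)[C@@H]21 | intermediate
21 | 4β-hydroxy-5βH-dauc-8-ene-6,7-dione (cis-fused) | CC(C)[C@]1(O)CC[C@]2(C)CC=C(C)C(=O)C(=O)[C@@H]21 | intermediate (not isolated)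
22 | 4β-hydroxy-5αH-dauc-8-ene-6,7-dione (trans-fused; keto form shown, in equilibrium with its C5 enol) | CC(C)[C@]1(O)CC[C@]2(C)CC=C(C)C(=O)C(=O)[C@H]21 | intermediate
23 | 4β,6α-dihydroxy-5αH-dauc-8-en-7-one | CC(C)[C@]1(O)CC[C@]2(C)CC=C(C)C(=O)[C@H](O)[C@H]21 | intermediate
24 | 4-(benzyloxy)benzoyl chloride | O=C(Cl)c1ccc(OCc2ccccc2)cc1 | starting material
25 | 4β-hydroxy-7-oxo-5αH-dauc-8-en-6α-yl 4-(benzyloxy)benzoate | CC(C)[C@]1(O)CC[C@]2(C)CC=C(C)C(=O)[C@H](OC(=O)c3ccc(OCc4ccccc4)cc3)[C@H]21 | intermediate
26 | 4β,8α,9α-trihydroxy-7-oxo-5αH-daucan-6α-yl 4-(benzyloxy)benzoate | CC(C)[C@]1(O)CC[C@]2(C)C[C@H](O)[C@](C)(O)C(=O)[C@H](OC(=O)c3ccc(OCc4ccccc4)cc3)[C@H]21 | intermediate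
27 | (3R,3aS,4R,6S,7S,8aR)-3,6,7-trihydroxy-6,8a-dimethyl-5-oxo-3-(propan-2-yl)decahydroazulen-4-yl 4-hydroxybenzoate (4β,8α,9α-trihydroxy-7-oxo-5αH-daucan-6α-yl 4-hydroxybenzoate) | CC(C)[C@]1(O)CC[C@]2(C)C[C@H](O)[C@](C)(O)C(=O)[C@H](OC(=O)c3ccc(O)cc3)[C@H]21 | target

Total step count: 14. Longest linear sequence: 14 steps (1 to 27); 24 enters at step 12.

Steps most likely to fail

1. Step 8. What may go wrong: simple reduction or reductive dimerisation of the cross-conjugated dienone may outrun the 5-exo coupling, and the exo preference of the samarium-bound oxygen over the isopropyl group at C4 may erode. The fallback is a polar aldol closure of the same bond; it sets out from 16 and returns at 22. The less substituted C5=C6 enone double bond is reduced in the conjugate sense with [(Ph3P)CuH]6 and the copper enolate is silylated to the silyl dienol ether F1. Rubottom oxidation with dimethyldioxirane gives the α′-hydroxy enone F2, and Dess–Martin oxidation gives the cyclic 6,7-dione F3, whose only enolisable position is C5. An amine-mediated intramolecular aldol addition (DBU or a bifunctional amine–thiourea, CH2Cl2) of C5 to the isopropyl ketone then closes C4–C5 and, after equilibration of C5, should give 22. The C4 configuration is less secure here than in step 8; a C4 epimer would be recycled by retro-aldol under the same conditions.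

2. Step 11. What may go wrong: the hindered tertiary C4 hydroxyl may exchange slowly with the borohydride, so that reduction occurs without internal delivery or on the enol tautomer at C7, giving the 6β-alcohol or leaving cis-fused material unconverted. The fallback sets out from 22 and returns at 23: a dynamic reductive kinetic resolution with an NADPH-dependent ketoreductase (glucose and glucose dehydrogenase for cofactor recycling, phosphate buffer/DMSO, 30 °C), screened for the enzyme that reduces C6 of the trans-fused keto tautomer to the 6α-alcohol while the C5 epimers interconvert through the enol. No new compound arises (F0).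

3. Step 13. What may go wrong: facial selectivity may be poor, or osmylation of the electron-poor α-methyl enone next to the bulky C6 ester may be sluggish. The fallback moves the dihydroxylation before the esterification and makes it hydroxyl-directed; it sets out from 23 and returns at 26. Stoichiometric OsO4·TMEDA (CH2Cl2, −78 °C, then aqueous Na2SO3), hydrogen-bonded to the 6α-hydroxyl, should deliver both oxygens to the α-face of C8=C9 and give the tetraol F4. 2,2-Dimethoxypropane and PPTS protect the cis-8,9-diol as the acetonide F5, acylation of the C6 hydroxyl with 24 (pyridine, DMAP) gives the ester acetonide F6, and aqueous acetic acid removes the acetonide to give 26.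

Further compounds
F1 | step 8 | trimethyl{[4,7-dimethyl-4-(4-methyl-3-oxopentyl)cyclohepta-1,6-dien-1-yl]oxy}silane (quaternary carbon as in 16) | CC(C)C(=O)CC[C@]1(C)CC=C(C)C(O[Si](C)(C)C)=CC1
F2 | step 8 | 7-hydroxy-2,5-dimethyl-5-(4-methyl-3-oxopentyl)cyclohept-2-en-1-one (quaternary carbon as in 16; C7 epimers) | CC(C)C(=O)CC[C@]1(C)CC=C(C)C(=O)C(O)C1
F3 | step 8 | 3,6-dimethyl-6-(4-methyl-3-oxopentyl)cyclohept-3-ene-1,2-dione (quaternary carbon as in 16) | CC(C)C(=O)CC[C@]1(C)CC=C(C)C(=O)C(=O)C1
F0 | step 11 | none | none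
F4 | step 13 | 4β,6α,8α,9α-tetrahydroxy-5αH-daucan-7-one | CC(C)[C@]1(O)CC[C@]2(C)C[C@H](O)[C@](C)(O)C(=O)[C@H](O)[C@H]21
F5 | step 13 | 4β,6α-dihydroxy-8α,9α-(isopropylidenedioxy)-5αH-daucan-7-one | CC(C)[C@]1(O)CC[C@]2(C)C[C@H](O5)[C@](C)(OC5(C)C)C(=O)[C@H](O)[C@H]21
F6 | step 13 | 4β-hydroxy-8α,9α-(isopropylidenedioxy)-7-oxo-5αH-daucan-6α-yl 4-(benzyloxy)benzoate | CC(C)[C@]1(O)CC[C@]2(C)C[C@H](O5)[C@](C)(OC5(C)C)C(=O)[C@H](OC(=O)c3ccc(OCc4ccccc4)cc3)[C@H]21
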